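**Strategy.** The route rests on cutting the C7–C8 bond of the hexacosanoyl chain. This is an unactivated CH2–CH2 link in an unbranched, stereocentre-free polymethylene chain, separated from the ester carbonyl C1 by the five methylenes C2–C6; the benzene ring of the benzyl ester is only a spectator. A mixed Kolbe electrolysis makes this bond in one operation: icosanoic acid and suberic acid monobenzyl ester each lose CO2 at the anode, and the nonadecyl and 7-(benzyloxy)-7-oxoheptyl radicals combine to give the complete C26 benzyl ester. The precursors are thus two carboxylic acids, each one carbon longer than the half it delivers. The half-ester comes from suberic acid and benzyl alcohol.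

Key step: step 2

Remark: the target has no stereocentre and no stereogenic double bond, so no step has to set or preserve configuration. Atom numbers C1–C26 refer to the hexacosanoyl chain, C1 being the ester carbonyl carbon.

**Step 1**
Reactants: 1 suberic acid (octanedioic acid); 2 benzyl alcohol
Product: 3 8-(benzyloxy)-8-oxooctanoic acid (suberic acid monobenzyl ester)
Conditions: 1 (2 equiv), 2 (1 equiv), TsOH·H2O (5 mol %), toluene, reflux, Dean–Stark; cool, filter off excess 1; extract 3 into aq. NaHCO3, acidify, extract
Reagents that add atoms: none
Why: Fischer esterification with azeotropic removal of water; the excess of diacid should favour the monoester, and the three components differ enough to be separated (diacid insoluble in cold toluene, diester neutral, monoester extractable as its carboxylate).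

**Step 2**
Reactants: 3 8-(benzyloxy)-8-oxooctanoic acid; 4 icosanoic acid (arachidic acid)
Product: 7 benzyl hexacosanoate, via nonadecyl radical 5 (not isolated), via 7-(benzyloxy)-7-oxoheptyl radical 6 (not isolated)
Conditions: 3 (3 equiv), 4 (1 equiv), KOH (10 mol % of total acid), acetone, 35–40 °C, undivided cell, RVC electrodes, rapid alternating polarity (50 ms), until 4 is consumed; chromatography on silica
Reagents that add atoms: none
Why: Partial neutralisation gives the carboxylates of 3 and 4, which are oxidised at the anode to acyloxy radicals that lose CO2 at once, so that the primary radicals 5 and 6 arise side by side at high local concentration and combine to form the C7–C8 bond, while the carboxyl protons are reduced to H2 at the cathode. The closest known reaction type is the mixed (cross) Kolbe electrolysis of a fatty acid with a dicarboxylic acid half-ester, the classical electrochemical chain extension of fatty acids. No ring is closed and no stereocentre is formed. The step needs cross- over homo-coupling, which two equally unbiased primary radicals cannot provide by themselves; it is secured by stoichiometry (threefold excess of 3, so that 5 should meet mainly 6) and by the fact that the two symmetrical side products, octatriacontane and dibenzyl tetradecanedioate, carry zero and two ester groups and should separate from monoester 7 on silica. It also needs one-electron (radical) over two-electron (cation) chemistry, which is favoured because both radicals are primary and unstabilised and because the alternating polarity limits over-oxidation. The benzyl ester should survive because the medium holds no alcohol and no free hydroxide (KOH is consumed as carboxylate) and the ester carbonyl lies six bonds from the radical centre.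

**Compound list**
1 | suberic acid (octanedioic acid) | OC(=O)CCCCCCC(=O)O | starting material
2 | benzyl alcohol | OCc1ccccc1 | starting material
3 | 8-(benzyloxy)-8-oxooctanoic acid (suberic acid monobenzyl ester) | OC(=O)CCCCCCC(=O)OCc1ccccc1 | intermediate
4 | icosanoic acid (arachidic acid) | CCCCCCCCCCCCCCCCCCCC(=O)O | starting material
5 | nonadecyl radical | [CH2]CCCCCCCCCCCCCCCCCC | intermediate
6 | 7-(benzyloxy)-7-oxoheptyl radical | [CH2]CCCCCC(=O)OCc1ccccc1 | intermediate
7 | benzyl hexacosanoate | CCCCCCCCCCCCCCCCCCCCCCCCCC(=O)OCc1ccccc1 | target

**Total step count:** 2
**Longest linear sequence:** 2 steps (1 → 3 → 7)

**Steps most likely to fail** (the route has only two steps, so both are listed)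

1. Step 2 (key step). What may go wrong: statistical radical pairing that gives mainly the two homodimers, passivation of the electrodes by precipitating waxy products, or over-oxidation of the radicals to cation-derived (non-Kolbe) products. Fallback, setting out from 2 and returning at 7: purchased 7-bromoheptanoic acid F1 would be esterified with benzyl alcohol 2 (TsOH cat., toluene, Dean–Stark) to benzyl 7-bromoheptanoate F2. Purchased 1-bromononadecane F3 would be converted with Mg in THF into nonadecylmagnesium bromide F4, which would be added slowly to F2 in THF/NMP with Li2CuCl4 (3 mol %) at −10 to 0 °C. The copper-catalysed sp3–sp3 Kumada-type coupling at the primary C–Br bond should outrun addition to the ester and form the same C7–C8 bond without statistical pairing, giving 7.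

2. Step 1. What may go wrong: the second esterification competing with the first, so that diester and recovered diacid dominate and monoester is lost in the separation. Fallback, setting out from 1 and returning at 3: 1 would be esterified exhaustively with excess 2 (TsOH cat., toluene, Dean–Stark) to dibenzyl octanedioate F5. F5 would then be monosaponified with NaOH (1.0 equiv) in THF–water at 0 °C, followed by HCl. Once one ester is cleaved, the carboxylate formed should disfavour attack of hydroxide on the same molecule, so the hydrolysis should stop at 3.

**Further compounds**
F1 | step 2 | 7-bromoheptanoic acid (purchased) | OC(=O)CCCCCCBr
F2 | step 2 | benzyl 7-bromoheptanoate | BrCCCCCCC(=O)OCc1ccccc1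
F3 | step 2 | 1-bromononadecane (purchased) | CCCCCCCCCCCCCCCCCCCBr
F4 | step 2 | nonadecylmagnesium bromide | CCCCCCCCCCCCCCCCCCC[Mg]Br
F5 | step 1 | dibenzyl octanedioate | O=C(CCCCCCC(=O)OCc1ccccc1)OCc1ccccc1
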